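**Retrosynthetic overview**

1. Target 13 is symmetric: ring A and ring B are identical benzene rings, each numbered C1 (CH2CH2 bridge), C2–Br, C3–OH, C4–OH, C5–Br, C6–Br. The strategy rests on the segment C2–C3–C4–C5: the adjacent hydroxylated carbons C3/C4 are read as an oxalate unit, the bromine-bearing C2/C5 beside them as the two α-carbons of an adipate whose ester groups later give way to bromine, and C1 as C3 of that adipate.
2. Last disconnection: all six C–Br bonds, made with Br2 on the bis(dihydroxyterephthalic acid) 12 (ipso-bromodecarboxylation at C2/C5, substitution at C6–H). Acid 12 comes from the bis(dione diester) 9 by aromatisation with Br2 and saponification.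
3. Key disconnection: C2–C3 and C4–C5 of both rings, giving tetraester 6 and two molecules of diethyl oxalate 7. Rings A and B are closed together in this one step and are the only rings the route has to build.
4. Tetraester 6 comes from 1,2-di(cyclohex-3-enyl)ethane 4 by oxidative cleavage of both ring alkenes and esterification. Diene 4 comes from copper-catalysed coupling of two molecules of bromide 2, made from commercial alcohol 1.

Key step: step 5

Assumption: alcohol 1 is used as the commercial racemate, so compounds 4 to 9 are diastereomer mixtures that are carried on together; every sp3 stereocentre becomes sp2 in step 6 and the target has no stereocentre.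

**Step 1**
Reactants: 1 cyclohex-3-en-1-ylmethanol
Product: 2 4-(bromomethyl)cyclohex-1-ene
Conditions: CBr4, PPh3, CH2Cl2, 0 °C → rt
Reagents that add atoms: carbon tetrabromide, BrC(Br)(Br)Br
Why: Appel reaction: the primary alcohol is activated as an alkoxyphosphonium ion and displaced by bromide in an SN2 step under neutral conditions, so the ring alkene is untouched and no rearrangement is expected.

**Step 2**
Reactants: 2 4-(bromomethyl)cyclohex-1-ene (two molar equivalents, used as two equal portions: the first is converted into Grignard reagent 3, the second is the electrophile)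
Product: 4 1,2-di(cyclohex-3-en-1-yl)ethane, via (cyclohex-3-en-1-ylmethyl)magnesium bromide 3 (not isolated)
Conditions: Mg, THF, 40 °C (first portion of 2); then second portion of 2, Li2CuCl4 (3 mol%), NMP, THF, 0 → 20 °C
Reagents that add atoms: 4-(bromomethyl)cyclohex-1-ene (second molar equivalent of 2), BrCC1CCC=CC1
Why: Copper-catalysed alkyl–alkyl cross-coupling of a primary Grignard reagent with a primary alkyl bromide (Kochi coupling with Li2CuCl4, NMP as accelerating additive) should join the CH2 carbon of Grignard reagent 3 to the CH2 carbon of a second molecule of 2 and so form the CH2–CH2 bridge of the C14 diene from two C7 halves, the isolated ring alkenes being inert; the two existing stereocentres are untouched, so a meso/racemic mixture is expected.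

**Step 3**
Reactants: 4 1,2-di(cyclohex-3-en-1-yl)ethane
Product: 5 3,3'-(ethane-1,2-diyl)dihexanedioic acid
Conditions: RuCl3·xH2O (2 mol%), NaIO4 (8.5 equiv), EtOAc/MeCN/H2O, 0 °C → rt
Reagents that add atoms: sodium periodate, [Na+].[O-]I(=O)(=O)=O
Why: Ruthenium tetroxide cleavage with catalytic RuCl3 and stoichiometric NaIO4 should cleave each cis-disubstituted ring alkene to two carboxylic acids, turning each cyclohex-3-enyl ring into a 3-substituted adipic acid, while the saturated bridge is left alone at room temperature.

**Step 4**
Reactants: 5 3,3'-(ethane-1,2-diyl)dihexanedioic acid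
Product: 6 tetraethyl 3,3'-(ethane-1,2-diyl)dihexanedioate
Conditions: EtOH, H2SO4 (cat.), toluene, reflux, Dean–Stark
Reagents that add atoms: ethanol, CCO
Why: Fischer esterification of four unhindered alkyl carboxylic acids, driven by excess ethanol and azeotropic removal of water.

**Step 5**
Reactants: 6 tetraethyl 3,3'-(ethane-1,2-diyl)dihexanedioate; 7 diethyl oxalate
Product: 9 tetraethyl 5,5'-(ethane-1,2-diyl)bis(2,3-dioxocyclohexane-1,4-dicarboxylate), via tetrasodium bis(dienediolate) 8 (not isolated)
Conditions: NaOEt (4.5 equiv), 7 (2.4 equiv), EtOH, 0 °C → reflux; then cold 2 M HCl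
Reagents that add atoms: none
Why: Ethoxide forms an ester enolate at one α-carbon of an adipate unit, which adds to the non-enolisable and strongly electrophilic oxalate 7 and expels ethoxide (crossed Claisen condensation); the α-carbon at the other end of the same unit then attacks the remaining ester carbonyl of the new oxalyl group, so that C2–C3 and C4–C5 of ring A and of ring B, four C–C bonds in all, are made in one operation. The closest known reaction is the NaOEt-mediated condensation of diethyl adipate itself with diethyl oxalate to diethyl 2,3-dioxocyclohexane-1,4-dicarboxylate, applied here in two directions to two adipate units that are insulated from each other by the CH2CH2 bridge. Each ring closes in the 6-(enolexo)-exo-trig mode, a Dieckmann-type acylation in which adipate carbons 2 to 5 and the two oxalate carbons form the six-membered ring. No stereocentre has to be controlled: the CH(CO2Et) centres are enolised in salt 8 and labile in 9, and the bridge-bearing carbons, carried as a diastereomer mixture, become sp2 in step 6. The selectivity needed is crossed acylation by oxalate ahead of Dieckmann closure of an adipate unit to a cyclopentanone and ahead of oxalyl cross-links between units; it is secured by the higher electrophilicity of oxalate used in excess, by the reversibility of every Claisen step in NaOEt/EtOH and by the fact that only the six-membered product can be deprotonated twice within one ring to a stabilised dienediolate, which is expected to separate as its sodium salt 8 and pull the equilibria over. The 3-substituent of each adipate unit hinders one α-carbon only slightly and leaves its acidity unchanged, so both units should behave like the parent diester.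

**Step 6**
Reactants: 9 tetraethyl 5,5'-(ethane-1,2-diyl)bis(2,3-dioxocyclohexane-1,4-dicarboxylate)
Product: 10 tetraethyl 5,5'-(ethane-1,2-diyl)bis(2,3-dihydroxybenzene-1,4-dicarboxylate)
Conditions: Br2 (2.1 equiv), CHCl3, 0 °C → reflux, dark
Reagents that add atoms: none
Why: Bromine-mediated dehydrogenation, known for the parent dione diester: bromination at an enol carbon α to an ester, loss of HBr towards the neighbouring CH2 on warming and enolisation of the resulting dienone should give the catechol, so one Br2 per ring removes two hydrogens and erases all sp3 stereocentres.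

**Step 7**
Reactants: 10 tetraethyl 5,5'-(ethane-1,2-diyl)bis(2,3-dihydroxybenzene-1,4-dicarboxylate)
Product: 12 5,5'-(ethane-1,2-diyl)bis(2,3-dihydroxybenzene-1,4-dicarboxylic acid), via tetrapotassium tetracarboxylate 11 (not isolated)
Conditions: KOH (12 equiv), H2O/EtOH, reflux, Ar; then 6 M HCl, 0 °C
Reagents that add atoms: potassium hydroxide, [K+].[OH-]
Why: Saponification (acyl–oxygen cleavage by hydroxide) of the four aryl esters; argon protects the catecholate from air oxidation, prolonged reflux is planned for the ester flanked by the bridge and a phenoxide, and cold acidification liberates the tetraacid.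

**Step 8**
Reactants: 12 5,5'-(ethane-1,2-diyl)bis(2,3-dihydroxybenzene-1,4-dicarboxylic acid)
Product: 13 5,5'-(ethane-1,2-diyl)bis(3,4,6-tribromobenzene-1,2-diol)
Conditions: Br2 (8 equiv), AcOH/H2O (4:1), 20 → 50 °C, dark; then aq. Na2S2O4
Reagents that add atoms: bromine, BrBr
Why: Ipso-bromodecarboxylation of ortho-hydroxybenzoic acids, the reaction by which salicylic acid gives 2,4,6-tribromophenol with bromine water: bromine attacks each carboxyl-bearing carbon (C2 and C5, each ortho to a hydroxyl), CO2 is lost with rearomatisation, and C6–H, para to the C3 hydroxyl, is brominated by ordinary electrophilic substitution; the dithionite wash destroys excess bromine and returns any over-oxidised o-quinone to the catechol.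

**Compound list**

1 | cyclohex-3-en-1-ylmethanol (racemic) | OCC1CCC=CC1 | starting material
2 | 4-(bromomethyl)cyclohex-1-ene (racemic) | BrCC1CCC=CC1 | intermediate
3 | (cyclohex-3-en-1-ylmethyl)magnesium bromide | Br[Mg]CC1CCC=CC1 | intermediate (not isolated)
4 | 1,2-di(cyclohex-3-en-1-yl)ethane (meso/racemic mixture) | C(CC1CCC=CC1)C1CCC=CC1 | intermediate
5 | 3,3'-(ethane-1,2-diyl)dihexanedioic acid (meso/racemic mixture) | OC(=O)CCC(CCC(CCC(O)=O)CC(O)=O)CC(O)=O | intermediate
6 | tetraethyl 3,3'-(ethane-1,2-diyl)dihexanedioate (meso/racemic mixture) | CCOC(=O)CCC(CCC(CCC(=O)OCC)CC(=O)OCC)CC(=O)OCC | intermediate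
7 | diethyl oxalate | CCOC(=O)C(=O)OCC | starting material
8 | tetrasodium 5,5'-(ethane-1,2-diyl)bis[1,4-bis(ethoxycarbonyl)cyclohexa-1,3-diene-2,3-diolate] (diastereomer mixture) | CCOC(=O)C1=C([O-])C([O-])=C(C(=O)OCC)C(CCC2CC(C(=O)OCC)=C([O-])C([O-])=C2C(=O)OCC)C1.[Na+].[Na+].[Na+].[Na+] | intermediate (not isolated)
9 | tetraethyl 5,5'-(ethane-1,2-diyl)bis(2,3-dioxocyclohexane-1,4-dicarboxylate) (keto form drawn; largely enolised, stereocentres labile) | CCOC(=O)C1CC(CCC2CC(C(=O)OCC)C(=O)C(=O)C2C(=O)OCC)C(C(=O)OCC)C(=O)C1=O | intermediate
10 | tetraethyl 5,5'-(ethane-1,2-diyl)bis(2,3-dihydroxybenzene-1,4-dicarboxylate) | CCOC(=O)c1cc(CCc2cc(C(=O)OCC)c(O)c(O)c2C(=O)OCC)c(C(=O)OCC)c(O)c1O | intermediate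
11 | tetrapotassium 5,5'-(ethane-1,2-diyl)bis(2,3-dihydroxybenzene-1,4-dicarboxylate) (drawn with free phenols; partly ionised as well under excess KOH) | [K+].[K+].[K+].[K+].[O-]C(=O)c1cc(CCc2cc(C([O-])=O)c(O)c(O)c2C([O-])=O)c(C([O-])=O)c(O)c1O | intermediate (not isolated)
12 | 5,5'-(ethane-1,2-diyl)bis(2,3-dihydroxybenzene-1,4-dicarboxylic acid) | OC(=O)c1cc(CCc2cc(C(O)=O)c(O)c(O)c2C(O)=O)c(C(O)=O)c(O)c1O | intermediate
13 | 5,5'-(ethane-1,2-diyl)bis(3,4,6-tribromobenzene-1,2-diol) | Oc1c(O)c(Br)c(CCc2c(Br)c(O)c(O)c(Br)c2Br)c(Br)c1Br | target

**Step count and risks**

Total step count: 8. Longest linear sequence: 8 steps (1 → 13).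

Steps most likely to fail:

1. Step 5. Dieckmann closure of an adipate unit to a five-membered β-keto ester may compete with acylation by oxalate. One unit may also stop at the open oxalyl stage, or oxalyl groups may link different units into oligomers. Fallback: setting out from 6, the rings are built by joining the two ester carbons of each adipate unit instead of acylating the α-carbons. An acyloin condensation with silyl trapping (Na, Me3SiCl, toluene, reflux), under which Dieckmann closure is suppressed, should give 1,2-bis[3,4-bis(trimethylsilyloxy)cyclohex-3-en-1-yl]ethane F1. Br2 (2 equiv) in CH2Cl2 at −78 °C should convert it into 4,4'-(ethane-1,2-diyl)bis(cyclohexane-1,2-dione) F2. Dehydrogenation over Pd/C in refluxing p-cymene should give 4,4'-(ethane-1,2-diyl)di(benzene-1,2-diol) F3. Excess Br2 in AcOH should then brominate the three free positions of each 4-alkylcatechol ring, and the sequence comes back to the route at 13.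

2. Step 8. Oxidation of the catechol rings to o-quinones by bromine may outrun ipso substitution, or ipso attack may stall at the carboxyl-bearing carbon flanked by the bridge, leaving carboxyl groups in place. Fallback: setting out from 12, the carboxyl groups are removed before any bromine is introduced. Protodecarboxylation (Cu powder, quinoline, 200 °C, Ar) should give 4,4'-(ethane-1,2-diyl)di(benzene-1,2-diol) F4. Br2 (6.5 equiv) in AcOH at room temperature should then substitute the three C–H positions of each ring, as in the conversion of catechol into tetrabromocatechol, and the sequence comes back to the route at 13.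

3. Step 2. β-Branching on both partners may slow the copper-catalysed coupling, so that halogen–metal exchange, reduction and elimination of the C7 fragments take over. Fallback: setting out from 2, the bridge is made by carbanion alkylation instead of cross-coupling. PhSO2Na in DMF at 80 °C should give [(cyclohex-3-en-1-ylmethyl)sulfonyl]benzene F5. Deprotonation with n-BuLi in THF/DMPU at −78 °C and alkylation with a second portion of 2 should give {[1,2-di(cyclohex-3-en-1-yl)ethyl]sulfonyl}benzene F6. Reductive desulfonylation with Na(Hg) and Na2HPO4 in MeOH should remove the sulfonyl group without touching the ring alkenes, and the sequence comes back to the route at 4.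

**Further compounds**

F1 | step 5 | 1,2-bis[3,4-bis(trimethylsilyloxy)cyclohex-3-en-1-yl]ethane | C[Si](C)(C)OC1=C(O[Si](C)(C)C)CC(CCC2CCC(O[Si](C)(C)C)=C(O[Si](C)(C)C)C2)CC1
F2 | step 5 | 4,4'-(ethane-1,2-diyl)bis(cyclohexane-1,2-dione) | O=C1CCC(CCC2CCC(=O)C(=O)C2)CC1=O
F3 | step 5 | 4,4'-(ethane-1,2-diyl)di(benzene-1,2-diol) | Oc1ccc(CCc2ccc(O)c(O)c2)cc1O
F4 | step 8 | 4,4'-(ethane-1,2-diyl)di(benzene-1,2-diol) | Oc1ccc(CCc2ccc(O)c(O)c2)cc1O
F5 | step 2 | [(cyclohex-3-en-1-ylmethyl)sulfonyl]benzene | O=S(=O)(CC1CCC=CC1)c1ccccc1
F6 | step 2 | {[1,2-di(cyclohex-3-en-1-yl)ethyl]sulfonyl}benzene | O=S(=O)(C(CC1CCC=CC1)C1CCC=CC1)c1ccccc1
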